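**Retrosynthetic overview**
1. The meso target is traced back to the alkynyl diacetate (CO2-templated hydration of a tertiary propargylic alcohol), then to the meso alkynyl triol (acetylation), then to trans-4,5-dihydroxy-5-(undec-1-ynyl)cyclopent-2-enone (Luche reduction).
2. Key disconnection: the ring bond between an alkene CH and the neighbouring oxygen-bearing CH. It is made by photochemical ring contraction of 3-(undec-1-ynyl)-4H-pyran-4-one with capture of water, which converts the flat heteroaromatic ring into the carbocycle with both hydroxyl stereocentres in place.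
3. Enabling feature: the cross-conjugated 4-pyranone ring, in which ring oxygen O1 lies between two unsubstituted sp2 CH carbons (C2 and C6) opposite the C4 carbonyl. On excitation C2 bonds to C6, O1 becomes an oxirane, and C3–C4–C5 becomes an oxyallyl zwitterion whose alkynyl-bearing terminus C3 takes up water.
4. The pyranone comes from 3-bromo-4H-pyran-4-one and 1-undecyne (Sonogashira), and the bromide from 4H-pyran-4-one.
5. Ring order: the purchased pyranone ring is consumed in step 3, where the only ring of the target (the cyclopentene) is formed; the oxirane (step 3) and the cyclic carbonate (step 6) are transient.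

Key step: step 3

Remark: the target is a meso compound (mirror plane through the carbinol carbon and the midpoint of the ring alkene; the two acetoxy groups are cis to each other and trans to the tertiary hydroxyl). Chiral intermediates are therefore made as racemates, and their SMILES show one enantiomer.

**Step 1**
Reactants: 1 4H-pyran-4-one
Product: 3 3-bromo-4H-pyran-4-one, via dibromide 2 (not isolated)
Conditions: Br2 (1.0 equiv), CH2Cl2, 0 °C; then Et3N, 0 °C to rt
Reagents that add atoms: bromine, BrBr
Why: Bromine adds across one enol-ether double bond of the vinylogous ester and Et3N then removes HBr by E1cB elimination (α-bromination of an enone by addition–elimination), one equivalent of Br2 holding the reaction at the monobromide.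

**Step 2**
Reactants: 3 3-bromo-4H-pyran-4-one; 4 1-undecyne
Product: 5 3-(undec-1-yn-1-yl)-4H-pyran-4-one
Conditions: PdCl2(PPh3)2 (3 mol %), CuI (5 mol %), Et3N, THF, 50 °C
Reagents that add atoms: none
Why: Sonogashira coupling of the α-bromo-enone C(sp2)–Br bond with the terminal alkyne, run with a tertiary amine because primary and secondary amines open 4-pyranones.

**Step 3**
Reactants: 5 3-(undec-1-yn-1-yl)-4H-pyran-4-one
Product: 8 rac-(4R,5S)-4,5-dihydroxy-5-(undec-1-yn-1-yl)cyclopent-2-en-1-one, via oxyallyl zwitterion 6 (not isolated), via epoxy enol 7 (not isolated)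
Conditions: hν (medium-pressure Hg lamp, Vycor filter), degassed MeCN–H2O (1:1), 5 mM, 10 °C
Reagents that add atoms: water, O
Why: Excitation of the pyranone triggers an excited-state disrotatory 4π closure across the O1-centred pentadienyl-type array, which bonds the two O-flanking CH carbons C2 and C6 and so closes the five-membered carbocycle as a bicyclo[3.1.0] system cis-fused to the new oxirane, giving oxyallyl zwitterion 6. Water then adds to an oxyallyl terminus on the convex face, anti to the oxirane oxygen, to give epoxy enol 7, whose enol opens the adjacent oxirane C–O bond (vinylogous β-elimination) and leaves the ring alkene and the secondary carbinol. The closest known reaction type is the photochemical rearrangement of 4-pyranones and 4-hydroxypyrylium cations with capture of hydroxylic solvent, which gives trans-4-hydroxy-5-alkoxy- or 4,5-dihydroxycyclopent-2-enones. The tertiary carbinol centre is set by the anti attack of water (controlled by the oxirane oxygen) and the secondary carbinol keeps the original C2–O1 bond, so the two hydroxyls should come out trans. The step needs water to attack the alkynyl-bearing terminus and not the CH terminus: the alkynyl group concentrates positive charge on its carbon (propargylic stabilisation) and, being linear, does not shield it, as in charge-controlled solvolytic capture of unsymmetrical oxyallyl cations, while high dilution suppresses pyranone photodimerisation.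

**Step 4**
Reactants: 8 rac-(4R,5S)-4,5-dihydroxy-5-(undec-1-yn-1-yl)cyclopent-2-en-1-one
Product: 9 (1r,2R,5S)-1-(undec-1-yn-1-yl)cyclopent-3-ene-1,2,5-triol
Conditions: NaBH4, CeCl3·7H2O, MeOH, −78 °C
Reagents that add atoms: none
Why: Luche reduction gives clean 1,2-reduction of the enone, and hydride should enter from the face of the tertiary hydroxyl, anti to both the neighbouring alkynyl group and the remote secondary hydroxyl, so the new carbinol comes out cis to the existing secondary one and the triol is meso.

**Step 5**
Reactants: 9 (1r,2R,5S)-1-(undec-1-yn-1-yl)cyclopent-3-ene-1,2,5-triol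
Product: 10 (1R,2r,3S)-2-hydroxy-2-(undec-1-yn-1-yl)cyclopent-4-ene-1,3-diyl diacetate
Conditions: Ac2O (2.5 equiv), pyridine, DMAP (5 mol %), CH2Cl2, 0 °C
Reagents that add atoms: acetic anhydride, CC(=O)OC(C)=O
Why: Acylation with Ac2O/pyridine esterifies the two secondary allylic hydroxyls, while the tertiary propargylic hydroxyl, flanked by two substituted carbons, should stay free under these mild conditions.

**Step 6**
Reactants: 10 (1R,2r,3S)-2-hydroxy-2-(undec-1-yn-1-yl)cyclopent-4-ene-1,3-diyl diacetate
Product: 12 (1R,2r,3S)-2-hydroxy-2-undecanoylcyclopent-4-ene-1,3-diyl diacetate, via alkylidene carbonate 11 (not isolated)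
Conditions: AgOAc (10 mol %), DBU (1.0 equiv), CO2 (1 MPa), MeCN, 25 °C; then H2O (5 equiv), 40 °C
Reagents that add atoms: carbon dioxide, O=C=O
Why: Silver-catalysed carboxylative cyclisation of the tertiary propargylic alcohol (5-exo-dig anti attack of the carbonate oxygen on the AgOAc-activated alkyne) places oxygen on the alkyne carbon next to the carbinol, and hydrolysis of the Z-alkylidene carbonate with loss of CO2 unmasks the α-hydroxy ketone (CO2-promoted hydration of propargylic alcohols; water supplies only the hydrogens), while the acetates should survive the bicarbonate-buffered medium and cannot migrate to the tertiary oxygen, which is trans to both.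

**Compound list**
1 | 4H-pyran-4-one | O=C1C=COC=C1 | starting material
2 | rac-trans-2,3-dibromo-2,3-dihydro-4H-pyran-4-one (formed in the flask, not isolated) | Br[C@H]1OC=CC(=O)[C@@H]1Br | intermediate
3 | 3-bromo-4H-pyran-4-one | O=C1C=COC=C1Br | intermediate
4 | 1-undecyne | C#CCCCCCCCCC | starting material
5 | 3-(undec-1-yn-1-yl)-4H-pyran-4-one | CCCCCCCCCC#CC1=COC=CC1=O | intermediate
6 | 4-(undec-1-yn-1-yl)-6-oxabicyclo[3.1.0]hex-3-en-2-ylium-3-olate, oxyallyl zwitterion (racemic, not isolated) | CCCCCCCCCC#CC1=C([O-])[CH+][C@H]2O[C@@H]12 | intermediate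
7 | 2-(undec-1-yn-1-yl)-6-oxabicyclo[3.1.0]hex-3-ene-2,3-diol, epoxy enol with the tertiary hydroxyl anti to the oxirane oxygen (racemic, not isolated) | CCCCCCCCCC#C[C@@]1(O)C(O)=C[C@H]2O[C@@H]12 | intermediate
8 | rac-(4R,5S)-4,5-dihydroxy-5-(undec-1-yn-1-yl)cyclopent-2-en-1-one (hydroxyls trans) | CCCCCCCCCC#C[C@@]1(O)C(=O)C=C[C@H]1O | intermediate
9 | (1r,2R,5S)-1-(undec-1-yn-1-yl)cyclopent-3-ene-1,2,5-triol (meso; secondary hydroxyls cis to each other and trans to the tertiary hydroxyl) | CCCCCCCCCC#C[C@@]1(O)[C@@H](O)C=C[C@H]1O | intermediate
10 | (1R,2r,3S)-2-hydroxy-2-(undec-1-yn-1-yl)cyclopent-4-ene-1,3-diyl diacetate (meso) | CCCCCCCCCC#C[C@@]1(O)[C@@H](OC(C)=O)C=C[C@H]1OC(C)=O | intermediate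
11 | (4Z)-4-decylidene-2-oxo-1,3-dioxaspiro[4.4]non-7-ene-6,9-diyl diacetate (meso; spiro oxygen O1 trans to both acetoxy groups; not isolated) | CCCCCCCCC/C=C1\OC(=O)O[C@@]12[C@@H](OC(C)=O)C=C[C@H]2OC(C)=O | intermediate
12 | (1R,2r,3S)-2-hydroxy-2-undecanoylcyclopent-4-ene-1,3-diyl diacetate, CNP0208983.3 (meso; acetoxy groups cis to each other and trans to the tertiary hydroxyl) | CCCCCCCCCCC(=O)[C@@]1(O)[C@@H](OC(C)=O)C=C[C@H]1OC(C)=O | target

Total step count: 6
Longest linear sequence: 6 steps (from 1)

**Steps most likely to fail**

1. Step 3. Water may be captured at the unsubstituted oxyallyl terminus or at the remote alkyne carbon instead of the alkynyl-bearing ring carbon. A pyranone without substituents at C2 and C6 may also photodimerise or close inefficiently. The fallback sets out from 4 and returns at 8; it buys the carbocycle and makes the trans-diol by classical epoxide hydrolysis. Sonogashira coupling of 4 with commercial 2-iodocyclopent-2-en-1-one F1 (PdCl2(PPh3)2, CuI, Et3N, THF) would give 2-(undec-1-yn-1-yl)cyclopent-2-en-1-one F2. Weitz–Scheffer epoxidation (H2O2, NaOH, MeOH, 0 °C) would give the epoxy ketone 1-(undec-1-yn-1-yl)-6-oxabicyclo[3.1.0]hexan-2-one F3. Enolisation on its only enolisable side (LiN(iPr)2, Me3SiCl, THF, −78 °C) would give the silyl enol ether trimethyl{[1-(undec-1-yn-1-yl)-6-oxabicyclo[3.1.0]hex-2-en-2-yl]oxy}silane F4, and Saegusa–Ito dehydrogenation (Pd(OAc)2, MeCN) the epoxy enone 1-(undec-1-yn-1-yl)-6-oxabicyclo[3.1.0]hex-3-en-2-one F5. Acid-catalysed opening of the oxirane by water at its allylic carbon with inversion (HClO4 cat., THF–H2O, 0 °C) should then deliver trans-diol 8.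

2. Step 6. Carboxylative cyclisation may be sluggish at the hindered, electron-poor tertiary alkoxide, and acetate may be lost during the aqueous stage. The fallback sets out from 10 and returns at 12. It replaces the CO2-derived carbonate tether by anchimeric participation of a flanking acetate: with Ph3PAuNTf2 (2 mol %) in 1,4-dioxane–H2O at 40 °C, the carbonyl oxygen of an acetoxy group cis to the alkynyl group should attack the gold-activated alkyne 6-exo-dig at the carbon next to the carbinol, and hydrolysis of the acyloxonium ion then gives the ketone and restores the acetate. No new isolated compound is made.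

3. Step 4. Facial selectivity of hydride delivery may be poor, giving the epimer with the two secondary hydroxyls trans. The fallback sets out from 8 and returns at 9. Selective silylation of the secondary hydroxyl (tBuMe2SiCl, imidazole, DMF) would give rac-(4R,5S)-4-[(tert-butyldimethylsilyl)oxy]-5-hydroxy-5-(undec-1-yn-1-yl)cyclopent-2-en-1-one F6. The bulky silyloxy group then shields its own face in a 1,2-reduction with iBu2AlH (toluene, −78 °C), which should give the cis-alcohol 5-[(tert-butyldimethylsilyl)oxy]-1-(undec-1-yn-1-yl)cyclopent-3-ene-1,2-diol F7 (ring oxygens at C2 and C5 cis, tertiary hydroxyl trans to both). Bu4NF (THF) then returns triol 9.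

**Further compounds**
F1 | step 3 | 2-iodocyclopent-2-en-1-one | O=C1CCC=C1I
F2 | step 3 | 2-(undec-1-yn-1-yl)cyclopent-2-en-1-one | CCCCCCCCCC#CC1=CCCC1=O
F3 | step 3 | 1-(undec-1-yn-1-yl)-6-oxabicyclo[3.1.0]hexan-2-one (racemic) | CCCCCCCCCC#C[C@]12O[C@H]1CCC2=O
F4 | step 3 | trimethyl{[1-(undec-1-yn-1-yl)-6-oxabicyclo[3.1.0]hex-2-en-2-yl]oxy}silane (racemic) | CCCCCCCCCC#C[C@]12O[C@H]1CC=C2O[Si](C)(C)C
F5 | step 3 | 1-(undec-1-yn-1-yl)-6-oxabicyclo[3.1.0]hex-3-en-2-one (racemic) | CCCCCCCCCC#C[C@]12O[C@H]1C=CC2=O
F6 | step 4 | rac-(4R,5S)-4-[(tert-butyldimethylsilyl)oxy]-5-hydroxy-5-(undec-1-yn-1-yl)cyclopent-2-en-1-one | CCCCCCCCCC#C[C@@]1(O)C(=O)C=C[C@H]1O[Si](C)(C)C(C)(C)C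
F7 | step 4 | 5-[(tert-butyldimethylsilyl)oxy]-1-(undec-1-yn-1-yl)cyclopent-3-ene-1,2-diol (racemic; ring oxygens at C2 and C5 cis, tertiary hydroxyl trans to both) | CCCCCCCCCC#C[C@@]1(O)[C@@H](O)C=C[C@H]1O[Si](C)(C)C(C)(C)C
F0 | step 6 | none | none
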